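The earlier runs and the new flask are calculated with constants of no real substance; the scatter is artificial.

Time is the setting I sort these flasks by, and I count it in powers of ten.

| setting | eta | delta | theta | maple | birch | oak |
|---|---|---|---|---|---|---|
| starting material | 0.50 M | 0.25 M | 1 M | 0.50 M | 0.50 M | 0.50 M |
| remark | run made earlier | run made earlier | run made earlier | everything together in a closed stirred flask, run for 20 h | one stirred flow tank at steady state, fed with the mixture as stated, mean residence time 100 h | a single well-mixed tank run continuously and read at steady state, 20 h in it on average |
| time |  |  |  | 20 h |  |  |

| run | time / h | intermediate A / % | target / % |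
|---|---|---|---|
| eta | 3.00 | 20 | 2 |
| eta | 6.00 | 29 | 3 |
| eta | 10.0 | 36 | 0 |
| eta | 12.0 | 40 | 4 |
| delta | 1.33 | 11 | 0 |
| delta | 3.00 | 23 | 0 |
| delta | 6.00 | 25 | 3 |
| delta | 15.0 | 39 | 10 |
| theta | 4.00 | 24 | 4 |
| theta | 8.00 | 38 | 4 |
| theta | 12.0 | 41 | 6 |
| theta | 15.0 | 42 | 9 |

(standard deviation of a reading: 2 percentage points)

- the stated concentrations are those of everything mixed, before any reaction; amounts are the same in each set-up
- the numbers in the tables scatter with a standard deviation of 2 percentage points
- the earlier runs were made in a closed, stirred flask
- a reading or a percentage of target counts all its forms, free or not

- order of the set-ups by the amount of intermediate A at the outlet or at the end, in percent of the starting material put in, highest first (maple / birch / oak)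
- amount of intermediate A at the outlet or at the end, in percent of the starting material put in, maple
- amount of intermediate A at the outlet or at the end, in percent of the starting material put in, birch
- amount of intermediate A at the outlet or at the end, in percent of the starting material put in, oak

I read the tables at equal times first. At 3.00 h, eta holds 20% of intermediate A and delta 23%, a gap of 3 percentage points with a scatter of 2 points on each reading, so I read no effect of the charge there and treat each step as first order.

Next I go down theta's column. Intermediate A gains 1 point between 12.0 h and 15.0 h, which lies inside the scatter, so I read a crest at 15.0 h. I call this the crest time t_c, the time at which intermediate A stops rising in a closed flask. That is my choice: the readings end at 15.0 h and show no fall.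

Eta's top row gives the filling constant. Intermediate A and target together make 22.0% at 3.00 h, so from this one scattered row I take k_in, the first-order rate constant from starting material to intermediate A, as 0.0828 h⁻¹.

Let k_out be the first-order rate constant for the loss of intermediate A. For two first-order steps in a row, with k_in and k_out of similar size, t_c lies close to the inverse of their geometric mean. On a logarithmic axis, then, 1/t_c stands midway between them. Here k_in stands 0.0941 decade above it, and k_out the same distance below, at 0.0537 h⁻¹.

For maple, the closed-flask chain gives 42.9%. In this chain, a tank of mean residence time τ holds as intermediate A the fraction k_inτ/(1+k_inτ) times 1/(1+k_outτ). That gives 30.1% for oak, whose 20 h on average lies 0.125 decade beyond t_c, and 14.0% for birch, which lies further out, at 0.824 decade.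

The forecast, which says intermediate A “levels off near 42%”, gives 42% for maple, 33% for oak and 24% for birch, in the order maple > oak > birch, which is higher than my reckoning in oak and in birch.

The flask gives 39.0% for maple, 26.2% for oak and 12.6% for birch, in the order maple > oak > birch, against my 42.9%, 30.1% and 14.0%.

    starting material + target ⇌ idle adduct, settled at all times (K = 46.0 M⁻¹)
    starting material ⇌ dormant form (K = 0.350, k = 0.00220 min⁻¹)
    starting material → intermediate A (k = 0.00160 min⁻¹)
    intermediate A → intermediate B (k = 8.00 × 10⁻⁴ min⁻¹)
    target ⇌ isomer of the product (K = 31.0, k = 5.60 × 10⁻⁴ min⁻¹)
    intermediate B → target (k = 0.00190 min⁻¹)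

By its forward path to intermediate A alone, starting material has a half-life of 7.2 h, and by its path to intermediate B alone, intermediate A has 14 h, so on these two paths emptying is slower than filling, with twice the half-life, or 0.301 decade. Measured from the t_c of 15.0 h, oak stands 0.125 decade out and holds 26.2%, while birch stands 0.824 decade out and holds 12.6%.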